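**Plan**
Locants follow spiro[4.5]decane: ring A = C1–C5 (C1 carbinol, C2 triene-bearing CH, C5 spiro), ring B = C5–C10 (C6 hydroxypropyl CH, C7 alkylidene, C10 methyl carbinol); C1'–C3' = the propanal unit.
Retrosynthetic cuts, in order: C16=C17 of the side chain (olefination with geranial); C7=C2' through a seven-membered lactone O1–C1' that also holds the aldehyde oxidation level; C1–C2 of ring A (carbonyl-ene); O–C10; C7–C8 and C9–C10 of ring B together; C5–C6.
Forward order: acyclic nitro keto ester, ring B, the C10 carbinol, spiro-closure of ring A, the lactone, the triene, the enal.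
Enabling feature: in ring B, C10 is a former acetyl C=O on the spiro carbon C5 and C7 can be an acidic CH–NO2 (later C=O, then the alkylidene carbon); they lie 1,4 across the unsubstituted C8–C9 bridge, so one vinylphosphonium unit is spliced in by conjugate addition at C8 and Wittig closure at C9=C10.
Stereochemistry: C5/C6 from the catalyst of the nitro-Michael step; C10 from CH2OH-directed epoxidation and hydride opening; C1/C2 from the ene transition state; C7=C2' from the lactone ring; C16=C17 from the phosphonate olefination; C18=C19 from geranial.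

Key step: step 4

Remark: 4 and 26 are taken as purchasable; in step 3 the cupreidine-derived catalyst or its cupreine-derived pseudoenantiomer is used, whichever delivers the drawn antipode (TBS = tert-butyldimethylsilyl, TES = triethylsilyl).

Step 1
Reactants: 1 ethyl acetoacetate; 2 5-bromo-2-methylpent-2-ene
Product: 3 ethyl 2-acetyl-6-methylhept-5-enoate (racemic)
Conditions: NaOEt, EtOH, reflux
Reagents that add atoms: none
Why: Acetoacetic ester C-alkylation of the stabilised enolate with a primary bromide; the labile stereocentre is fixed only in step 3.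

Step 2
Reactants: 4 4-(tert-butyldimethylsilyloxy)butanal; 5 nitromethane
Product: 8 (E)-tert-butyldimethyl(5-nitropent-4-enyloxy)silane, via nitro alcohol 6 (not isolated), via mesylate 7 (not isolated)
Conditions: MeNO2 (5 equiv), KOtBu (10 mol%), THF/tBuOH, 0 °C; then MsCl, Et3N, CH2Cl2, −20 → 0 °C
Reagents that add atoms: none
Why: Henry addition followed by β-elimination of the mesylate should give the conjugated nitroalkene as its thermodynamic E isomer.

Step 3
Reactants: 3 ethyl 2-acetyl-6-methylhept-5-enoate; 8 (E)-tert-butyldimethyl(5-nitropent-4-enyloxy)silane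
Product: 9 ethyl (2R)-2-acetyl-6-methyl-2-[(2S)-1-nitro-5-(TBSO)pentan-2-yl]hept-5-enoate
Conditions: 9-O-(9-phenanthryl)cupreidine (10 mol%), THF, −20 °C
Reagents that add atoms: none
Why: Asymmetric organocatalytic Michael addition of an α-substituted β-keto ester to a nitroalkene, in which the quinuclidine-bound enolate and the phenol-bound nitroalkene meet in one ion-paired transition state that sets the quaternary centre (future C5) and the adjacent CH (future C6) together.

Step 4
Reactants: 9 ethyl (2R)-2-acetyl-6-methyl-2-[(2S)-1-nitro-5-(TBSO)pentan-2-yl]hept-5-enoate; 10 vinyltriphenylphosphonium bromide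
Product: 13 ethyl 2-methyl-1-(4-methylpent-3-enyl)-5-nitro-6-[3-(TBSO)propyl]cyclohex-2-ene-1-carboxylate (C1 and C6 as set in 9; C5 epimers), via phosphonium salt 11 (not isolated), via phosphorus ylide 12 (not isolated)
Conditions: DBU (20 mol%), DMF, −20 °C; then KOtBu (2.1 equiv), THF, −40 → 0 °C; AcOH
Reagents that add atoms: none
Why: Catalytic DBU turns the CH2NO2 group into a nitronate whose carbon (C7) adds to the β-carbon of the vinylphosphonium salt (C8) to give salt 11, and KOtBu then generates ylide 12 at C9 beside the more acidic nitro C–H, which attacks the acetyl carbonyl (C10) and collapses through an oxaphosphetane to the C9=C10 alkene and Ph3PO. The closest known reaction type is the vinylphosphonium annulation, in which a stabilised carbanion adds to vinyltriphenylphosphonium bromide and the resulting ylide olefinates a tethered ketone to a cycloalkene. Ring B is closed by a 6-exo-trig attack of the ylide carbon on the ketone followed by cycloelimination. No lasting stereocentre is formed: C7 stays an epimer mixture that is erased in step 12, C10 becomes trigonal and receives its hydroxyl in steps 6 and 7, and C5 and C6 carry no acidic hydrogen here. The step needs C- over O-alkylation of the nitronate (favoured by the soft phosphonium acceptor), ketone over ester selectivity in the olefination (the methyl ketone is far more electrophilic than the neopentyl-type ester), and trapping of the nitronate faster than its retro-Michael loss of the β-keto ester enolate, which the low stationary nitronate concentration under catalytic DBU, the low temperature and an excess of 10 should secure.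

Step 5
Reactants: 13 ethyl 2-methyl-1-(4-methylpent-3-enyl)-5-nitro-6-[3-(TBSO)propyl]cyclohex-2-ene-1-carboxylate
Product: 14 [2-methyl-1-(4-methylpent-3-enyl)-5-nitro-6-[3-(TBSO)propyl]cyclohex-2-en-1-yl]methanol
Conditions: LiBH4, MeOH (1 equiv), THF, 0 → 40 °C
Reagents that add atoms: none
Why: Borohydride reduction of the ester, which leaves the nitro group, both alkenes and the silyl ether untouched, unmasks the primary alcohol that directs step 6.

Step 6
Reactants: 14 [2-methyl-1-(4-methylpent-3-enyl)-5-nitro-6-[3-(TBSO)propyl]cyclohex-2-en-1-yl]methanol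
Product: 15 [2,3-epoxy-2-methyl-1-(4-methylpent-3-enyl)-5-nitro-6-[3-(TBSO)propyl]cyclohexyl]methanol (oxirane oxygen cis to CH2OH)
Conditions: VO(acac)2 (5 mol%), tBuOOH, CH2Cl2, 0 °C → rt
Reagents that add atoms: tert-butyl hydroperoxide, CC(C)(C)OO
Why: Hydroxyl-directed epoxidation: the vanadium alkoxide of the homoallylic alcohol delivers oxygen to the face of C9=C10 that carries the CH2OH group, which puts the C10 oxygen cis to the future C1 as the target requires, while the remote trisubstituted alkene is not activated.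

Step 7
Reactants: 15 [2,3-epoxy-2-methyl-1-(4-methylpent-3-enyl)-5-nitro-6-[3-(TBSO)propyl]cyclohexyl]methanol
Product: 16 2-(hydroxymethyl)-1-methyl-2-(4-methylpent-3-enyl)-4-nitro-3-[3-(TBSO)propyl]cyclohexan-1-ol (tertiary OH cis to CH2OH)
Conditions: LiEt3BH (4 equiv), THF, 0 °C → rt; aq. NH4Cl
Reagents that add atoms: none
Why: Hydride opening of the trisubstituted epoxide at its less substituted carbon (C9) leaves the C10–O bond intact and so turns the directed epoxide into the tertiary alcohol of the target configuration; the nitro group should sit out the step as its nitronate and return on protonation.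

Step 8
Reactants: 16 2-(hydroxymethyl)-1-methyl-2-(4-methylpent-3-enyl)-4-nitro-3-[3-(TBSO)propyl]cyclohexan-1-ol
Product: 17 2-hydroxy-2-methyl-1-(4-methylpent-3-enyl)-5-nitro-6-[3-(TBSO)propyl]cyclohexane-1-carbaldehyde
Conditions: Dess–Martin periodinane, NaHCO3, CH2Cl2, 0 °C
Reagents that add atoms: none
Why: Dess–Martin oxidation of the primary neopentyl alcohol under buffered, non-basic conditions spares the tertiary alcohol and avoids retro-aldol cleavage of the β-hydroxy aldehyde.

Step 9
Reactants: 17 2-hydroxy-2-methyl-1-(4-methylpent-3-enyl)-5-nitro-6-[3-(TBSO)propyl]cyclohexane-1-carbaldehyde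
Product: 18 2-methyl-1-(4-methylpent-3-enyl)-5-nitro-6-[3-(TBSO)propyl]-2-(triethylsilyloxy)cyclohexane-1-carbaldehyde
Conditions: Et3SiOTf, 2,6-lutidine, CH2Cl2, −78 °C
Reagents that add atoms: triethylsilyl trifluoromethanesulfonate, CC[Si](CC)(CC)OS(=O)(=O)C(F)(F)F
Why: Silyl triflate silylation of the hindered tertiary alcohol (the aldehyde has no α-hydrogen) installs a bulky, non-chelating ether that is wanted for the facial control of step 10.

Step 10
Reactants: 18 2-methyl-1-(4-methylpent-3-enyl)-5-nitro-6-[3-(TBSO)propyl]-2-(triethylsilyloxy)cyclohexane-1-carbaldehyde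
Product: 19 10-methyl-7-nitro-2-(prop-1-en-2-yl)-6-[3-(TBSO)propyl]-10-(triethylsilyloxy)spiro[4.5]decan-1-ol (C1 C2 C5 C6 C10 as in 30; C7 epimers)
Conditions: Me2AlCl (2 equiv), CH2Cl2, −78 → −40 °C
Reagents that add atoms: none
Why: Lewis acid promoted intramolecular carbonyl-ene reaction (type 1) in which a concerted six-centre hydrogen transfer from one methyl group closes the five-membered ring A with the new hydroxyl and isopropenyl groups cis, and the aluminium-bound carbonyl oxygen is expected to turn away from the fully substituted C10 toward C6–H, so that O1 and the alkenyl group end on the C6 face of ring A.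

Step 11
Reactants: 19 10-methyl-7-nitro-2-(prop-1-en-2-yl)-6-[3-(TBSO)propyl]-10-(triethylsilyloxy)spiro[4.5]decan-1-ol; 20 2-(diethoxyphosphoryl)propanoic acid
Product: 21 10-methyl-7-nitro-2-(prop-1-en-2-yl)-6-[3-(TBSO)propyl]-10-(triethylsilyloxy)spiro[4.5]decan-1-yl 2-(diethoxyphosphoryl)propanoate
Conditions: DCC, DMAP, CH2Cl2, 0 °C → rt
Reagents that add atoms: none
Why: Steglich esterification of the only free hydroxyl group attaches the phosphonate that will be used for the ring-controlled olefination.

Step 12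
Reactants: 21 10-methyl-7-nitro-2-(prop-1-en-2-yl)-6-[3-(TBSO)propyl]-10-(triethylsilyloxy)spiro[4.5]decan-1-yl 2-(diethoxyphosphoryl)propanoate
Product: 22 10-methyl-7-oxo-2-(prop-1-en-2-yl)-6-[3-(TBSO)propyl]-10-(triethylsilyloxy)spiro[4.5]decan-1-yl 2-(diethoxyphosphoryl)propanoate
Conditions: KOtBu (1.0 equiv), THF, 0 °C; then N-methylmorpholine N-oxide, Pr4N[RuO4] (10 mol%), 4 Å molecular sieves, MeCN, rt
Reagents that add atoms: N-methylmorpholine N-oxide, C[N+]1([O-])CCOCC1
Why: Oxidative Nef reaction: the nitronate of the most acidic C–H is oxidised at carbon by the perruthenate/N-oxide couple and releases nitrite to give the C7 ketone, which removes the uncontrolled C7 centre.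

Step 13
Reactants: 22 10-methyl-7-oxo-2-(prop-1-en-2-yl)-6-[3-(TBSO)propyl]-10-(triethylsilyloxy)spiro[4.5]decan-1-yl 2-(diethoxyphosphoryl)propanoate
Product: 23 tricyclic lactone of (Z)-2-[1-hydroxy-10-methyl-2-(prop-1-en-2-yl)-6-[3-(TBSO)propyl]-10-(triethylsilyloxy)spiro[4.5]decan-7-ylidene]propanoic acid (seven-membered ring O1–C1'–C2'=C7–C6–C5–C1)
Conditions: LiCl, DBU, MeCN (0.003 M), rt
Reagents that add atoms: none
Why: Intramolecular Horner–Wadsworth–Emmons olefination of the ketone under mild LiCl/amine conditions; the seven-membered lactone can only hold a cis ring alkene, so C1' is forced onto the C6 side of C7=C2', which is the geometry of the target enal.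

Step 14
Reactants: 23 tricyclic lactone with the 2-(prop-1-en-2-yl) group
Product: 24 the 2-(3-chloroprop-1-en-2-yl) analogue of lactone 23
Conditions: Ca(OCl)2, solid CO2, CH2Cl2/H2O, 0 °C
Reagents that add atoms: calcium hypochlorite, [Ca+2].[O-]Cl.[O-]Cl
Why: Ene-type allylic chlorination by hypochlorous acid formed in situ attacks the electron-rich 1,1-disubstituted alkene at its CH2 terminus with loss of a methyl proton, whereas the ring alkene is deactivated by the lactone carbonyl.

Step 15
Reactants: 24 the 2-(3-chloroprop-1-en-2-yl) lactone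
Product: 25 the 2-[3-(diethoxyphosphoryl)prop-1-en-2-yl] analogue of lactone 23
Conditions: P(OEt)3 (neat), NaI (10 mol%), 120 °C
Reagents that add atoms: triethyl phosphite, CCOP(OCC)OCC
Why: Michaelis–Arbuzov reaction of the primary allylic chloride, in which direct and allylic substitution give the same product because the 2-substituted allyl unit is symmetrical.

Step 16
Reactants: 25 the allylic phosphonate lactone; 26 geranial
Product: 27 the lactone of 23 carrying the complete (3E,5E)-6,10-dimethylundeca-1,3,5,9-tetraen-2-yl group at C2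
Conditions: LiN(iPr)2, THF, −78 °C; then 26, −78 → 0 °C
Reagents that add atoms: none
Why: Horner–Wadsworth–Emmons reaction of the allylic phosphonate anion with the enal forms C16=C17 with the usual E preference of phosphonate olefination and carries the (E)-trisubstituted alkene of geranial over unchanged.

Step 17
Reactants: 27 the triene lactone
Product: 29 (Z)-2-[2-[(3E,5E)-6,10-dimethylundeca-1,3,5,9-tetraen-2-yl]-1-hydroxy-10-methyl-6-[3-(TBSO)propyl]-10-(triethylsilyloxy)spiro[4.5]decan-7-ylidene]propanal, via lactol 28 (not isolated)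
Conditions: iBu2AlH (1.2 equiv), CH2Cl2, −78 °C; aq. KNaC4H4O6
Reagents that add atoms: none
Why: Partial reduction of the lactone by iBu2AlH at low temperature stops at the aluminium hemiacetal, and the seven-membered lactol released on work-up should open to the conjugated hydroxy enal with the alkene geometry fixed in step 13.

Step 18
Reactants: 29 the bis-silyl ether of the target
Product: 30 (2Z)-2-[(1R,2S,5S,6R,10S)-2-[(3E,5E)-6,10-dimethylundeca-1,3,5,9-tetraen-2-yl]-1,10-dihydroxy-6-(3-hydroxypropyl)-10-methylspiro[4.5]decan-7-ylidene]propanal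
Conditions: HF·pyridine, pyridine, THF, 0 °C → rt
Reagents that add atoms: none
Why: Fluoride-mediated cleavage of the primary TBS and tertiary TES ethers under buffered conditions that the enal and the triene should tolerate.

**Compound list**
1 | ethyl acetoacetate | CCOC(=O)CC(C)=O | starting material
2 | 5-bromo-2-methylpent-2-ene | CC(C)=CCCBr | starting material
3 | ethyl 2-acetyl-6-methylhept-5-enoate (racemic) | CCOC(=O)C(CCC=C(C)C)C(C)=O | intermediate
4 | 4-(tert-butyldimethylsilyloxy)butanal | O=CCCCO[Si](C)(C)C(C)(C)C | starting material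
5 | nitromethane | C[N+](=O)[O-] | starting material
6 | 1-nitro-5-(tert-butyldimethylsilyloxy)pentan-2-ol (racemic) | [O-][N+](=O)CC(O)CCCO[Si](C)(C)C(C)(C)C | intermediate
7 | methanesulfonate of 6 | CS(=O)(=O)OC(C[N+](=O)[O-])CCCO[Si](C)(C)C(C)(C)C | intermediate
8 | (E)-tert-butyldimethyl(5-nitropent-4-enyloxy)silane | [O-][N+](=O)/C=C/CCCO[Si](C)(C)C(C)(C)C | intermediate
9 | ethyl (2R)-2-acetyl-6-methyl-2-[(2S)-1-nitro-5-(tert-butyldimethylsilyloxy)pentan-2-yl]hept-5-enoate | CC(C)=CCC[C@](C(C)=O)([C@H](CCCO[Si](C)(C)C(C)(C)C)C[N+](=O)[O-])C(=O)OCC | intermediate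
10 | vinyltriphenylphosphonium bromide | C=C[P+](c1ccccc1)(c1ccccc1)c1ccccc1.[Br-] | starting material
11 | phosphonium bromide formed by addition of the nitronate of 9 to 10 (C7 epimers) | CC(C)=CCC[C@](C(C)=O)([C@H](CCCO[Si](C)(C)C(C)(C)C)C(CC[P+](c1ccccc1)(c1ccccc1)c1ccccc1)[N+](=O)[O-])C(=O)OCC.[Br-] | intermediate
12 | phosphorus ylide derived from 11 | CC(C)=CCC[C@](C(C)=O)([C@H](CCCO[Si](C)(C)C(C)(C)C)C(CC=P(c1ccccc1)(c1ccccc1)c1ccccc1)[N+](=O)[O-])C(=O)OCC | intermediate
13 | ethyl 2-methyl-1-(4-methylpent-3-enyl)-5-nitro-6-[3-(tert-butyldimethylsilyloxy)propyl]cyclohex-2-ene-1-carboxylate (C1, C6 as drawn; C5 epimers) | CC(C)=CCC[C@]1([C@H](CCCO[Si](C)(C)C(C)(C)C)C(CC=C1C)[N+](=O)[O-])C(=O)OCC | intermediate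
14 | [2-methyl-1-(4-methylpent-3-enyl)-5-nitro-6-[3-(tert-butyldimethylsilyloxy)propyl]cyclohex-2-en-1-yl]methanol | CC(C)=CCC[C@]1([C@H](CCCO[Si](C)(C)C(C)(C)C)C(CC=C1C)[N+](=O)[O-])CO | intermediate
15 | 2,3-epoxide of 14, oxirane oxygen cis to CH2OH | CC(C)=CCC[C@]1([C@H](CCCO[Si](C)(C)C(C)(C)C)C(C[C@@H]2O[C@]12C)[N+](=O)[O-])CO | intermediate
16 | 2-(hydroxymethyl)-1-methyl-2-(4-methylpent-3-enyl)-4-nitro-3-[3-(tert-butyldimethylsilyloxy)propyl]cyclohexan-1-ol, tertiary OH cis to CH2OH | CC(C)=CCC[C@]1([C@H](CCCO[Si](C)(C)C(C)(C)C)C(CC[C@]1(C)O)[N+](=O)[O-])CO | intermediate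
17 | 2-hydroxy-2-methyl-1-(4-methylpent-3-enyl)-5-nitro-6-[3-(tert-butyldimethylsilyloxy)propyl]cyclohexane-1-carbaldehyde | CC(C)=CCC[C@]1([C@H](CCCO[Si](C)(C)C(C)(C)C)C(CC[C@]1(C)O)[N+](=O)[O-])C=O | intermediate
18 | 2-O-triethylsilyl ether of 17 | CC(C)=CCC[C@]1([C@H](CCCO[Si](C)(C)C(C)(C)C)C(CC[C@]1(C)O[Si](CC)(CC)CC)[N+](=O)[O-])C=O | intermediate
19 | 10-methyl-7-nitro-2-(prop-1-en-2-yl)-6-[3-(tert-butyldimethylsilyloxy)propyl]-10-(triethylsilyloxy)spiro[4.5]decan-1-ol (C1, C2, C5, C6, C10 as in 30; C7 epimers) | C=C(C)[C@@H]1CC[C@]2([C@H](CCCO[Si](C)(C)C(C)(C)C)C(CC[C@]2(C)O[Si](CC)(CC)CC)[N+](=O)[O-])[C@@H]1O | intermediate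
20 | 2-(diethoxyphosphoryl)propanoic acid | CCOP(=O)(OCC)C(C)C(=O)O | starting material
21 | 1-O-[2-(diethoxyphosphoryl)propanoyl] ester of 19 | C=C(C)[C@@H]1CC[C@]2([C@H](CCCO[Si](C)(C)C(C)(C)C)C(CC[C@]2(C)O[Si](CC)(CC)CC)[N+](=O)[O-])[C@@H]1OC(=O)C(C)P(=O)(OCC)OCC | intermediate
22 | 7-oxo analogue of 21 | C=C(C)[C@@H]1CC[C@]2([C@H](CCCO[Si](C)(C)C(C)(C)C)C(=O)CC[C@]2(C)O[Si](CC)(CC)CC)[C@@H]1OC(=O)C(C)P(=O)(OCC)OCC | intermediate
23 | tricyclic (Z)-lactone, O1–C1'(=O)–C2'(CH3)=C7 | C=C(C)[C@@H]1CC[C@]2([C@H](CCCO[Si](C)(C)C(C)(C)C)/C(=C(/C)C3=O)CC[C@]2(C)O[Si](CC)(CC)CC)[C@@H]1O3 | intermediate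
24 | 2-(3-chloroprop-1-en-2-yl) analogue of 23 | C=C(CCl)[C@@H]1CC[C@]2([C@H](CCCO[Si](C)(C)C(C)(C)C)/C(=C(/C)C3=O)CC[C@]2(C)O[Si](CC)(CC)CC)[C@@H]1O3 | intermediate
25 | 2-[3-(diethoxyphosphoryl)prop-1-en-2-yl] analogue of 23 | C=C(CP(=O)(OCC)OCC)[C@@H]1CC[C@]2([C@H](CCCO[Si](C)(C)C(C)(C)C)/C(=C(/C)C3=O)CC[C@]2(C)O[Si](CC)(CC)CC)[C@@H]1O3 | intermediate
26 | geranial, (2E)-3,7-dimethylocta-2,6-dienal | CC(C)=CCC/C(C)=C/C=O | starting material
27 | lactone 23 carrying the (3E,5E)-6,10-dimethylundeca-1,3,5,9-tetraen-2-yl group at C2 | C=C(/C=C/C=C(\C)CCC=C(C)C)[C@@H]1CC[C@]2([C@H](CCCO[Si](C)(C)C(C)(C)C)/C(=C(/C)C3=O)CC[C@]2(C)O[Si](CC)(CC)CC)[C@@H]1O3 | intermediate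
28 | lactol from reduction of 27 (anomers) | C=C(/C=C/C=C(\C)CCC=C(C)C)[C@@H]1CC[C@]2([C@H](CCCO[Si](C)(C)C(C)(C)C)/C(=C(/C)C3O)CC[C@]2(C)O[Si](CC)(CC)CC)[C@@H]1O3 | intermediate
29 | 3''-O-TBS, 10-O-TES bis-silyl ether of 30 | C=C(/C=C/C=C(\C)CCC=C(C)C)[C@@H]1CC[C@]2([C@H](CCCO[Si](C)(C)C(C)(C)C)/C(=C(/C)C=O)CC[C@]2(C)O[Si](CC)(CC)CC)[C@@H]1O | intermediate
30 | (2Z)-2-[(1R,2S,5S,6R,10S)-2-[(3E,5E)-6,10-dimethylundeca-1,3,5,9-tetraen-2-yl]-1,10-dihydroxy-6-(3-hydroxypropyl)-10-methylspiro[4.5]decan-7-ylidene]propanal | C=C(/C=C/C=C(\C)CCC=C(C)C)[C@@H]1CC[C@]2([C@H](CCCO)/C(=C(/C)C=O)CC[C@]2(C)O)[C@@H]1O | target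

**Count and risks**
Total steps: 18. Longest linear sequence: 17 steps (steps 1 and 3–18 from 1; the branch through step 2 from 4 is equally long).

Most likely to fail, in this order:

Step 4. The nitronate may revert by retro-Michael loss of the β-keto ester enolate before it is trapped, and olefination of the hindered ketone may be slow. The fallback builds the same two bonds in separate, non-basic events and sets out from 9. Zerovalent-palladium-catalysed Tsuji–Trost allylation with allyl methyl carbonate (Pd(PPh3)4, THF, rt, base only in catalytic amount) gives the C7-allyl nitro ketone F1. Methylenation of the acetyl group with Cp2TiMe2 (toluene, 65 °C), which is non-basic and prefers the ketone to the ester, gives the isopropenyl diene F2. Ring-closing metathesis of the allyl and isopropenyl groups (second-generation Grubbs catalyst, RuCl2(H2IMes)(PCy3)(=CHPh), CH2Cl2, 40 °C) closes ring B and comes back to 13.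

Step 10. Facial discrimination at the aldehyde may be poor, or a stepwise cationic pathway may erode the cis relation, so that C1 forms as an epimer mixture. The fallback sets C1 by hydride delivery instead and sets out from 18. The ene reaction is run as in step 10 and the product is accepted as 19 together with its C1 epimer F3. Dess–Martin oxidation of the mixture gives the single cyclopentanone F4. Reduction with LiB(s-Bu)3H (THF, −78 °C) should bring hydride in from the face opposite the two lower-face α-substituents (the C2 isopropenyl group and C6), giving the alcohol cis to the isopropenyl group and coming back to 19.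

Step 13. Closure of the seven-membered ring at the hindered ketone may be slow, leaving time for base-induced epimerisation at C6 next to the ketone. The fallback closes the ring under non-basic reductive conditions and sets out from 19. Acylation with 2-bromopropanoyl bromide (pyridine, CH2Cl2, 0 °C) gives the bromo ester F5. The Nef conditions of step 12 give the bromo keto ester F6. SmI2 (THF, −78 °C) effects an intramolecular Reformatsky addition to the ketone and gives the β-hydroxy lactone F7. Dehydration (SOCl2, pyridine, 0 °C) toward the acidic C2' hydrogen comes back to 23, with the alkene geometry again fixed by the ring.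

**Further compounds**
F1 | step 4 | ethyl 2-acetyl-6-methyl-2-[2-nitro-7-(tert-butyldimethylsilyloxy)hept-... C7-allyl derivative of 9 (C7 epimers) | CC(C)=CCC[C@](C(C)=O)([C@H](CCCO[Si](C)(C)C(C)(C)C)C(CC=C)[N+](=O)[O-])C(=O)OCC
F2 | step 4 | isopropenyl analogue of F1 (acetyl C=O replaced by C=CH2) | CC(C)=CCC[C@](C(C)=C)([C@H](CCCO[Si](C)(C)C(C)(C)C)C(CC=C)[N+](=O)[O-])C(=O)OCC
F3 | step 10 | C1 epimer of 19 | C=C(C)[C@@H]1CC[C@]2([C@H](CCCO[Si](C)(C)C(C)(C)C)C(CC[C@]2(C)O[Si](CC)(CC)CC)[N+](=O)[O-])[C@H]1O
F4 | step 10 | 10-methyl-7-nitro-2-(prop-1-en-2-yl)-6-[3-(tert-butyldimethylsilyloxy)propyl]-10-(triethylsilyloxy)spiro[4.5]decan-1-one | C=C(C)[C@@H]1CC[C@]2([C@H](CCCO[Si](C)(C)C(C)(C)C)C(CC[C@]2(C)O[Si](CC)(CC)CC)[N+](=O)[O-])C1=O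
F5 | step 13 | 1-O-(2-bromopropanoyl) ester of 19 | C=C(C)[C@@H]1CC[C@]2([C@H](CCCO[Si](C)(C)C(C)(C)C)C(CC[C@]2(C)O[Si](CC)(CC)CC)[N+](=O)[O-])[C@@H]1OC(=O)C(C)Br
F6 | step 13 | 7-oxo analogue of F5 | C=C(C)[C@@H]1CC[C@]2([C@H](CCCO[Si](C)(C)C(C)(C)C)C(=O)CC[C@]2(C)O[Si](CC)(CC)CC)[C@@H]1OC(=O)C(C)Br
F7 | step 13 | 7-hydroxy-7,2'-dihydro analogue of lactone 23 (β-hydroxy lactone, C7 and C2' epimers) | C=C(C)[C@@H]1CC[C@]2([C@H](CCCO[Si](C)(C)C(C)(C)C)C(O)(C(C)C3=O)CC[C@]2(C)O[Si](CC)(CC)CC)[C@@H]1O3
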